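Cuts (retrosynthesis): C7–C11 (alkenyl addition to a C7 ketone); C9=C10 and C1=C2 together (one ene–yne–ene metathesis that makes both rings); C7–C8 (allylboration of a C7 aldehyde); the C3–O ester bond; C2–C3 (alkenyl Grignard addition); C10≡C1 (alkynylation of a C10 aldehyde); C4–C5 (Ireland–Claisen).
Enabling feature: the heteroannular diene C9=C10–C1=C2 across rings A and B has the ring-fusion carbon C10 at its centre, bonded to quaternary C5; this is the imprint of an ethynyl group (C10, C1) on C5 between a vinyl arm (C6–C9) and an isobutenyl arm (C4–C2).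
Forward order: the open chain is built around C5 (C4–C5, then C10≡C1, C2–C3, the C3 ester, C7–C8); ring A (C5–C6–C7–C8–C9–C10) closes first and ring B (C10–C1–C2–C3–C4–C5) directly after in the same flask; C11–C13 is attached last and C8/C13 are adjusted.
Stereochemistry: C4 and C5 by chirality transfer from an (S)-allylic carbinol (asymmetric transfer hydrogenation) through a chair Ireland–Claisen transition state; C3 by Felkin–Anh addition beside C4; C7 by equatorial attack on the bicyclic ketone anti to the axial C5 methyl; C8 is a temporary, catalyst-set centre erased by the last oxidation; the side-chain centre is bought.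
Key step: step 21

Remark: positions are numbered as in eremophilane (ring B: C1–C5 and C10; ring A: C5–C10; C11–C13 on C7; methyls C14 on C5 and C15 on C4). Bicyclic compounds are named on this skeleton and acyclic ones systematically; "dimethyloctadienoate" always means the (2E,4E,6R)-4,6-dimethylocta-2,4-dienoate ester.

Step 1
Reactants: 1 4,4-diethoxybut-1-yne
Product: 3 6,6-diethoxyhex-3-yn-2-one, via lithium acetylide 2 (not isolated)
Conditions: n-BuLi, THF, −78 °C; MeC(O)N(OMe)Me, −78 to 0 °C; aq NH4Cl
Reagents that add atoms: N-methoxy-N-methylacetamide CON(C)C(C)=O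
Why: Acylation of a lithium acetylide with a Weinreb amide stops at the ketone because the chelated tetrahedral adduct survives until the near-neutral quench, which also spares the acetal.

Step 2
Reactants: 3 6,6-diethoxyhex-3-yn-2-one
Product: 4 (2S)-6,6-diethoxyhex-3-yn-2-ol
Conditions: Ru[(S,S)-TsNCH(Ph)CH(Ph)NH](p-cymene) (1 mol%), i-PrOH, rt
Reagents that add atoms: none
Why: Noyori asymmetric transfer hydrogenation of an alkynyl ketone with the base-free amido complex, in which the (S,S)-ligand distinguishes alkynyl from methyl and should give the (S)-propargylic carbinol without touching the base-sensitive CH2 next to the acetal.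

Step 3
Reactants: 4 (2S)-6,6-diethoxyhex-3-yn-2-ol
Product: 6 (2S,3Z)-6,6-diethoxy-4-iodohex-3-en-2-ol, via cyclic alkenylalanate 5 (not isolated)
Conditions: NaAlH2(OCH2CH2OMe)2, THF, 0 °C to rt; I2, THF, −78 °C; aq Na2S2O3, aq potassium sodium tartrate
Reagents that add atoms: iodine [I][I]
Why: Hydroxyl-directed trans-hydroalumination of a propargylic alcohol puts aluminium on the distal alkyne carbon in a five-membered alkoxyalanate, and iodinolysis of the C–Al bond with retention gives the (Z)-iodide.

Step 4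
Reactants: 6 (2S,3Z)-6,6-diethoxy-4-iodohex-3-en-2-ol
Product: 7 (2S,3E)-6,6-diethoxy-4-methylhex-3-en-2-ol
Conditions: Me2CuLi (from MeLi and CuI, excess), Et2O, −20 to 0 °C; aq NH4Cl
Reagents that add atoms: methyllithium [Li]C
Why: Stereoretentive substitution of an alkenyl iodide by a Gilman cuprate installs the future C14 methyl cis to the carbinol carbon, so the trisubstituted olefin is (E).

Step 5
Reactants: 7 (2S,3E)-6,6-diethoxy-4-methylhex-3-en-2-ol; 8 propanoyl chloride
Product: 9 (2S,3E)-6,6-diethoxy-4-methylhex-3-en-2-yl propanoate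
Conditions: pyridine, DMAP (cat.), CH2Cl2, 0 °C to rt
Reagents that add atoms: none
Why: DMAP-catalysed O-acylation of a secondary allylic alcohol under basic conditions, which leave the carbinol centre and the acetal untouched.

Step 6
Reactants: 9 (2S,3E)-6,6-diethoxy-4-methylhex-3-en-2-yl propanoate
Product: 12 (2S,3R,4E)-3-(2,2-diethoxyethyl)-2,3-dimethylhex-4-enoic acid, via silyl ketene acetal 10 (not isolated), via trimethylsilyl ester 11 (not isolated)
Conditions: LiN(i-Pr)2, THF/DMPU (3:1), −78 °C; Me3SiCl, Et3N, −78 °C to rt, then 50 °C; aq citric acid (pH 4–5), 0 °C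
Reagents that add atoms: none
Why: Ireland–Claisen rearrangement in which DMPU-assisted enolisation gives the enolate with methyl cis to O-metal and its silyl ketene acetal rearranges through a chair with the carbinol methyl equatorial, so the (S)-carbinol and the (E)-olefin are translated into the 2S,3R pair (future C4 and C5, methyls syn) and an (E)-propenyl group while the C4–C5 bond forms.

Step 7
Reactants: 12 (2S,3R,4E)-3-(2,2-diethoxyethyl)-2,3-dimethylhex-4-enoic acid
Product: 14 (2S,3R,4E)-3-(2,2-diethoxyethyl)-N-methoxy-N,2,3-trimethylhex-4-enamide, via acyl imidazole 13 (not isolated)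
Conditions: 1,1'-carbonyldiimidazole, CH2Cl2, rt; MeNH(OMe)·HCl, rt
Reagents that add atoms: N,O-dimethylhydroxylamine hydrochloride CNOC.Cl
Why: Amide coupling through the acyl imidazole is a near-neutral activation that should neither epimerise C2 nor open the acetal, and the freshly made acid is used at once so that its carboxyl group cannot attack the acetal.

Step 8
Reactants: 14 (2S,3R,4E)-3-(2,2-diethoxyethyl)-N-methoxy-N,2,3-trimethylhex-4-enamide
Product: 16 (2S,3S)-5,5-diethoxy-3-formyl-N-methoxy-N,2,3-trimethylpentanamide, via secondary ozonide 15 (not isolated)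
Conditions: O3, CH2Cl2, −78 °C (Sudan Red 7B end point); PPh3, −78 °C to rt
Reagents that add atoms: ozone [O-][O+]=O
Why: Ozonolysis with reductive work-up cleaves the only olefin (the indicator dye stops the gas before the acetal C–H bond is attacked) and unveils the future C10 as an aldehyde without an α-hydrogen.

Step 9
Reactants: 16 (2S,3S)-5,5-diethoxy-3-formyl-N-methoxy-N,2,3-trimethylpentanamide
Product: 17 (2S,3S)-5,5-diethoxy-3-ethynyl-N-methoxy-N,2,3-trimethylpentanamide
Conditions: dimethyl (1-diazo-2-oxopropyl)phosphonate, K2CO3, MeOH, 0 °C to rt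
Reagents that add atoms: dimethyl (1-diazo-2-oxopropyl)phosphonate CC(=O)C(=[N+]=[N-])P(=O)(OC)OC
Why: Seyferth–Gilbert homologation in the Ohira–Bestmann form converts the non-enolisable aldehyde into the terminal alkyne (the reagent carbon becomes C1) under carbonate conditions too mild to epimerise the amide α-centre.

Step 10
Reactants: 17 (2S,3S)-5,5-diethoxy-3-ethynyl-N-methoxy-N,2,3-trimethylpentanamide
Product: 18 (2S,3S)-5,5-diethoxy-3-ethynyl-2,3-dimethylpentanal
Conditions: i-Bu2AlH, THF, −78 °C; aq potassium sodium tartrate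
Reagents that add atoms: none
Why: Partial reduction of a Weinreb amide, whose chelated aluminium hemiaminal holds the aldehyde oxidation level until work-up while alkyne and acetal are inert at −78 °C; the α-methyl aldehyde is used at once to avoid epimerisation.

Step 11
Reactants: 18 (2S,3S)-5,5-diethoxy-3-ethynyl-2,3-dimethylpentanal; 19 2-methylprop-1-enylmagnesium bromide
Product: 20 (4S,5S,6S)-6-(2,2-diethoxyethyl)-2,5,6-trimethyloct-2-en-7-yn-4-ol
Conditions: THF, −78 to −40 °C; aq NH4Cl
Reagents that add atoms: none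
Why: Felkin–Anh addition of an alkenyl Grignard reagent to an α-methyl aldehyde, with the quaternary carbon as the large group anti to the nucleophile, should give the carbinol syn to the α-methyl (4S, the future C3), and addition should outrun deprotonation of the hindered alkyne at −78 °C.

Step 12
Reactants: 21 (R)-2-methylbutanoic acid
Product: 22 (R)-2-methylbutan-1-ol
Conditions: LiAlH4, Et2O, 0 °C to rt; H2O, aq NaOH
Reagents that add atoms: none
Why: Hydride reduction of a carboxylic acid to the primary alcohol does not involve the α-stereocentre.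

Step 13
Reactants: 22 (R)-2-methylbutan-1-ol
Product: 24 (2E,4R)-2,4-dimethylhex-2-enal, via (R)-2-methylbutanal 23 (not isolated)
Conditions: TEMPO (cat.), PhI(OAc)2, CH2Cl2, rt; then Ph3P=C(Me)CHO, 40 °C
Reagents that add atoms: 2-(triphenylphosphoranylidene)propanal CC(C=O)=P(c1ccccc1)(c1ccccc1)c1ccccc1
Why: Oxoammonium (TEMPO) oxidation gives the volatile, epimerisable aldehyde under non-basic conditions and Wittig olefination with a stabilised ylide traps it in the same flask, which should give the (E)-enal.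

Step 14
Reactants: 24 (2E,4R)-2,4-dimethylhex-2-enal
Product: 25 ethyl (2E,4E,6R)-4,6-dimethylocta-2,4-dienoate
Conditions: (EtO)2P(O)CH2CO2Et, NaH, THF, 0 °C to rt
Reagents that add atoms: triethyl phosphonoacetate CCOC(=O)CP(=O)(OCC)OCC
Why: Horner–Wadsworth–Emmons olefination of the enal with a stabilised phosphonate anion should give the (2E,4E)-dienoate.

Step 15
Reactants: 25 ethyl (2E,4E,6R)-4,6-dimethylocta-2,4-dienoate
Product: 26 (2E,4E,6R)-4,6-dimethylocta-2,4-dienoic acid
Conditions: LiOH, THF/MeOH/H2O, rt; 1 M HCl to pH 3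
Reagents that add atoms: lithium hydroxide [Li+].[OH-]
Why: Saponification at room temperature is too weakly basic to deconjugate the dienoate or disturb the remote stereocentre.

Step 16
Reactants: 20 (4S,5S,6S)-6-(2,2-diethoxyethyl)-2,5,6-trimethyloct-2-en-7-yn-4-ol; 26 (2E,4E,6R)-4,6-dimethylocta-2,4-dienoic acid
Product: 28 (4S,5S,6S)-6-(2,2-diethoxyethyl)-2,5,6-trimethyloct-2-en-7-yn-4-yl dimethyloctadienoate, via mixed anhydride 27 (not isolated)
Conditions: 26, 2,4,6-trichlorobenzoyl chloride, Et3N, toluene, rt; then 20, DMAP, toluene, rt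
Reagents that add atoms: none
Why: Yamaguchi esterification, in which the DMAP-activated mixed anhydride acylates the hindered secondary allylic alcohol with retention at carbon, and capping the C3 oxygen now prevents it from closing a lactol onto C7 once the acetal is opened.

Step 17
Reactants: 28 (4S,5S,6S)-6-(2,2-diethoxyethyl)-2,5,6-trimethyloct-2-en-7-yn-4-yl dimethyloctadienoate
Product: 29 (4S,5S,6S)-6-ethynyl-2,5,6-trimethyl-8-oxooct-2-en-4-yl dimethyloctadienoate
Conditions: TsOH·H2O (10 mol%), acetone/H2O (10:1), rt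
Reagents that add atoms: water O
Why: Acid-catalysed hydrolysis (transacetalisation to acetone) of an unhindered aliphatic diethyl acetal proceeds at room temperature, where the allylic ester should not ionise.

Step 18
Reactants: 30 (E)-3-(tert-butyldimethylsilyloxy)prop-1-enylboronic acid pinacol ester
Product: 31 (E)-3-(tert-butyldimethylsilyloxy)prop-2-enylboronic acid pinacol ester
Conditions: [Ir(cod)(PPh2Me)2]PF6 (3 mol%, activated with H2), THF, rt, argon
Reagents that add atoms: none
Why: Iridium-hydride-catalysed olefin transposition (1,3-hydrogen shift) moves the double bond into conjugation with oxygen, and the bulky silyl group should favour the (E)-γ-silyloxyallylboronate.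

Step 19
Reactants: 29 (4S,5S,6S)-6-ethynyl-2,5,6-trimethyl-8-oxooct-2-en-4-yl dimethyloctadienoate; 31 (E)-3-(tert-butyldimethylsilyloxy)prop-2-enylboronic acid pinacol ester
Product: 32 (4S,5S,6S,8R,9S)-9-(tert-butyldimethylsilyloxy)-6-ethynyl-8-hydroxy-2,5,6-trimethylundeca-2,10-dien-4-yl dimethyloctadienoate
Conditions: (S)-TRIP [(S)-3,3'-bis(2,4,6-triisopropylphenyl)-1,1'-binaphthyl-2,2'-diyl hydrogen phosphate] (5 mol%), 4 Å molecular sieves, toluene, −30 °C; aq NaHCO3
Reagents that add atoms: none
Why: Chiral-phosphoric-acid-catalysed allylboration through a closed chair transition state forms C7–C8; the (E)-boronate gives the anti (8R,9S) pair and the (S)-acid is chosen to send the reagent to the Si face of the aldehyde, so the silyloxy carbon (future C8) is set by the catalyst and not by the remote quaternary centre.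

Step 20
Reactants: 32 (4S,5S,6S,8R,9S)-9-(tert-butyldimethylsilyloxy)-6-ethynyl-8-hydroxy-2,5,6-trimethylundeca-2,10-dien-4-yl dimethyloctadienoate
Product: 33 (4S,5S,6S,9S)-9-(tert-butyldimethylsilyloxy)-6-ethynyl-2,5,6-trimethyl-8-oxoundeca-2,10-dien-4-yl dimethyloctadienoate
Conditions: Dess–Martin periodinane, NaHCO3, CH2Cl2, 0 °C to rt
Reagents that add atoms: none
Why: Buffered Dess–Martin oxidation of the secondary alcohol gives the C7 ketone without epimerising the α-silyloxy centre or moving the β,γ-double bond.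

Step 21
Reactants: 33 (4S,5S,6S,9S)-9-(tert-butyldimethylsilyloxy)-6-ethynyl-2,5,6-trimethyl-8-oxoundeca-2,10-dien-4-yl dimethyloctadienoate
Product: 34 (3S,4S,5S,8S)-8-(tert-butyldimethylsilyloxy)-7-oxo-11,12,13-trinoreremophila-1,9-dien-3-yl dimethyloctadienoate
Conditions: second-generation Grubbs catalyst RuCl2(H2IMes)(PCy3)(=CHPh) (10 mol%), 1,4-benzoquinone (20 mol%), toluene (0.002 M), 60 °C, argon purge
Reagents that add atoms: none
Why: The ruthenium alkylidene should load on the only monosubstituted olefin (the C9 vinyl group) and the C9 alkylidene then adds across the ethynyl group with C9 bonding to the proximal alkyne carbon C10, which closes ring A (C5–C6–C7–C8–C9–C10) in the exo mode and leaves a conjugated vinylcarbene on C1. That carbene closes ring B (C10–C1–C2–C3–C4–C5) by ring-closing olefin metathesis onto the isobutenyl group, and the expelled isopropylidene unit leaves as 2-methylpropene after the next initiation. The closest known reaction type is the group-selective ene–yne–ene (dienyne) ring-closing metathesis that turns an ethynyl-bearing carbon with two olefin arms into a fused bicyclic 1,3-diene. Both closures are six-membered and intramolecular (ring A by exo enyne metathesis, ring B by olefin metathesis of the vinylcarbene), and quaternary C5 holds the three reacting groups together. No stereocentre is formed, and C3, C4, C5 and C8 are carried through unchanged. The selectivity needed is initiation at C9 and not at C2 (a C2 alkylidene would close a five-membered ring onto C10); it is secured by making C2 part of a trisubstituted olefin beside the bulky C3 ester, while the dienoate olefins are electron-poor or trisubstituted and should stay out.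

Step 22
Reactants: 35 2-bromoprop-2-en-1-ol
Product: 36 (2-bromoprop-2-enyloxy)(tert-butyl)dimethylsilane
Conditions: t-BuMe2SiCl, imidazole, CH2Cl2, rt
Reagents that add atoms: tert-butyldimethylsilyl chloride CC(C)(C)[Si](C)(C)Cl
Why: Imidazole-promoted silylation of a primary alcohol.

Step 23
Reactants: 34 (3S,4S,5S,8S)-8-(tert-butyldimethylsilyloxy)-7-oxo-11,12,13-trinoreremophila-1,9-dien-3-yl dimethyloctadienoate; 36 (2-bromoprop-2-enyloxy)(tert-butyl)dimethylsilane
Product: 39 (3S,4S,5S,7S,8S)-8,13-bis(tert-butyldimethylsilyloxy)-7-hydroxyeremophila-1,9,11(12)-trien-3-yl dimethyloctadienoate, via alkenyllithium 37 (not isolated), via alkenylcerium dichloride 38 (not isolated)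
Conditions: 36, t-BuLi (2 equiv), Et2O, −78 °C; CeCl3, THF, −78 °C; then 34, THF, −78 °C; aq NH4Cl
Reagents that add atoms: none
Why: Bromine–lithium exchange, transmetallation to the weakly basic alkenylcerium reagent and 1,2-addition to the ketone along the equatorial trajectory (anti to the axial C5 methyl, unhindered by the pseudo-equatorial C8 silyl ether) should place the alkenyl group trans and the new hydroxyl cis to that methyl (7S), while the hindered dienoate is left alone at −78 °C.

Step 24
Reactants: 39 (3S,4S,5S,7S,8S)-8,13-bis(tert-butyldimethylsilyloxy)-7-hydroxyeremophila-1,9,11(12)-trien-3-yl dimethyloctadienoate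
Product: 40 (3S,4S,5S,7S,8S)-7,8,13-trihydroxyeremophila-1,9,11(12)-trien-3-yl dimethyloctadienoate
Conditions: HF·pyridine, pyridine, THF, 0 °C to rt
Reagents that add atoms: none
Why: Fluoride cleavage of both silyl ethers with pyridine-buffered HF, conditions under which the esters and the tertiary allylic alcohol are stable.

Step 25
Reactants: 40 (3S,4S,5S,7S,8S)-7,8,13-trihydroxyeremophila-1,9,11(12)-trien-3-yl dimethyloctadienoate
Product: 41 (3S,4S,5S,7S,8S)-13-acetoxy-7,8-dihydroxyeremophila-1,9,11(12)-trien-3-yl dimethyloctadienoate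
Conditions: AcCl, 2,4,6-collidine, CH2Cl2, −78 °C
Reagents that add atoms: acetyl chloride CC(=O)Cl
Why: Kinetic acylation with acetyl chloride and a hindered pyridine base at low temperature should pick the primary allylic hydroxyl over the hindered secondary and the tertiary one.

Step 26
Reactants: 41 (3S,4S,5S,7S,8S)-13-acetoxy-7,8-dihydroxyeremophila-1,9,11(12)-trien-3-yl dimethyloctadienoate
Product: 42 (3S,4S,5S,7S)-13-acetoxy-7-hydroxy-8-oxoeremophila-1,9,11(12)-trien-3-yl dimethyloctadienoate (CNP0160850.1)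
Conditions: Dess–Martin periodinane, NaHCO3, CH2Cl2, 0 °C
Reagents that add atoms: none
Why: Dess–Martin oxidation of the secondary dienylic alcohol gives the cross-conjugated ketone, removes the temporary C8 stereocentre and cannot touch the tertiary C7 hydroxyl.

Compound list
1 | 4,4-diethoxybut-1-yne | C#CCC(OCC)OCC | starting material
2 | (4,4-diethoxybut-1-yn-1-yl)lithium | [Li]C#CCC(OCC)OCC | intermediate
3 | 6,6-diethoxyhex-3-yn-2-one | CC(=O)C#CCC(OCC)OCC | intermediate
4 | (2S)-6,6-diethoxyhex-3-yn-2-ol | C[C@H](O)C#CCC(OCC)OCC | intermediate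
5 | sodium (5S)-3-(2,2-diethoxyethyl)-2,2-bis(2-methoxyethoxy)-5-methyl-2,5-dihydro-1,2-oxaluminol-2-uide (cyclic alkenylalanate) | C[C@@H]1O[Al-](OCCOC)(OCCOC)C(CC(OCC)OCC)=C1.[Na+] | intermediate
6 | (2S,3Z)-6,6-diethoxy-4-iodohex-3-en-2-ol | C[C@H](O)/C=C(\I)CC(OCC)OCC | intermediate
7 | (2S,3E)-6,6-diethoxy-4-methylhex-3-en-2-ol | C[C@H](O)/C=C(\C)CC(OCC)OCC | intermediate
8 | propanoyl chloride | CCC(=O)Cl | starting material
9 | (2S,3E)-6,6-diethoxy-4-methylhex-3-en-2-yl propanoate | CCC(=O)O[C@@H](C)/C=C(\C)CC(OCC)OCC | intermediate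
10 | (1Z)-1-{[(2S,3E)-6,6-diethoxy-4-methylhex-3-en-2-yl]oxy}-1-(trimethylsilyloxy)prop-1-ene (silyl ketene acetal) | C/C=C(\O[Si](C)(C)C)O[C@@H](C)/C=C(\C)CC(OCC)OCC | intermediate
11 | trimethylsilyl (2S,3R,4E)-3-(2,2-diethoxyethyl)-2,3-dimethylhex-4-enoate | C[Si](C)(C)OC(=O)[C@@H](C)[C@](C)(CC(OCC)OCC)/C=C/C | intermediate
12 | (2S,3R,4E)-3-(2,2-diethoxyethyl)-2,3-dimethylhex-4-enoic acid | OC(=O)[C@@H](C)[C@](C)(CC(OCC)OCC)/C=C/C | intermediate
13 | 1-[(2S,3R,4E)-3-(2,2-diethoxyethyl)-2,3-dimethylhex-4-enoyl]imidazole | O=C([C@@H](C)[C@](C)(CC(OCC)OCC)/C=C/C)n1ccnc1 | intermediate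
14 | (2S,3R,4E)-3-(2,2-diethoxyethyl)-N-methoxy-N,2,3-trimethylhex-4-enamide | CON(C)C(=O)[C@@H](C)[C@](C)(CC(OCC)OCC)/C=C/C | intermediate
15 | (2S,3S)-5,5-diethoxy-N-methoxy-N,2,3-trimethyl-3-(5-methyl-1,2,4-trioxolan-3-yl)pentanamide (secondary ozonide) | CON(C)C(=O)[C@@H](C)[C@](C)(CC(OCC)OCC)C1OOC(C)O1 | intermediate
16 | (2S,3S)-5,5-diethoxy-3-formyl-N-methoxy-N,2,3-trimethylpentanamide | CON(C)C(=O)[C@@H](C)[C@](C)(CC(OCC)OCC)C=O | intermediate
17 | (2S,3S)-5,5-diethoxy-3-ethynyl-N-methoxy-N,2,3-trimethylpentanamide | CON(C)C(=O)[C@@H](C)[C@](C)(CC(OCC)OCC)C#C | intermediate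
18 | (2S,3S)-5,5-diethoxy-3-ethynyl-2,3-dimethylpentanal | O=C[C@@H](C)[C@](C)(CC(OCC)OCC)C#C | intermediate
19 | 2-methylprop-1-enylmagnesium bromide | CC(C)=C[Mg]Br | starting material
20 | (4S,5S,6S)-6-(2,2-diethoxyethyl)-2,5,6-trimethyloct-2-en-7-yn-4-ol | C#C[C@@](C)(CC(OCC)OCC)[C@H](C)[C@@H](O)C=C(C)C | intermediate
21 | (R)-2-methylbutanoic acid | CC[C@@H](C)C(=O)O | starting material
22 | (R)-2-methylbutan-1-ol | CC[C@@H](C)CO | intermediate
23 | (R)-2-methylbutanal | CC[C@@H](C)C=O | intermediate
24 | (2E,4R)-2,4-dimethylhex-2-enal | O=C/C(C)=C/[C@H](C)CC | intermediate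
25 | ethyl (2E,4E,6R)-4,6-dimethylocta-2,4-dienoate | CCOC(=O)/C=C/C(C)=C/[C@H](C)CC | intermediate
26 | (2E,4E,6R)-4,6-dimethylocta-2,4-dienoic acid | OC(=O)/C=C/C(C)=C/[C@H](C)CC | intermediate
27 | (2E,4E,6R)-4,6-dimethylocta-2,4-dienoic 2,4,6-trichlorobenzoic anhydride | O=C(OC(=O)/C=C/C(C)=C/[C@H](C)CC)c1c(Cl)cc(Cl)cc1Cl | intermediate
28 | (4S,5S,6S)-6-(2,2-diethoxyethyl)-2,5,6-trimethyloct-2-en-7-yn-4-yl (2E,4E,6R)-4,6-dimethylocta-2,4-dienoate | C#C[C@@](C)(CC(OCC)OCC)[C@H](C)[C@@H](OC(=O)/C=C/C(C)=C/[C@H](C)CC)C=C(C)C | intermediate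
29 | (4S,5S,6S)-6-ethynyl-2,5,6-trimethyl-8-oxooct-2-en-4-yl (2E,4E,6R)-4,6-dimethylocta-2,4-dienoate | C#C[C@@](C)(CC=O)[C@H](C)[C@@H](OC(=O)/C=C/C(C)=C/[C@H](C)CC)C=C(C)C | intermediate
30 | (E)-3-(tert-butyldimethylsilyloxy)prop-1-enylboronic acid pinacol ester | CC(C)(C)[Si](C)(C)OC/C=C/B1OC(C)(C)C(C)(C)O1 | starting material
31 | (E)-3-(tert-butyldimethylsilyloxy)prop-2-enylboronic acid pinacol ester | CC(C)(C)[Si](C)(C)O/C=C/CB1OC(C)(C)C(C)(C)O1 | intermediate
32 | (4S,5S,6S,8R,9S)-9-(tert-butyldimethylsilyloxy)-6-ethynyl-8-hydroxy-2,5,6-trimethylundeca-2,10-dien-4-yl (2E,4E,6R)-4,6-dimethylocta-2,4-dienoate | C#C[C@@](C)(C[C@@H](O)[C@@H](O[Si](C)(C)C(C)(C)C)C=C)[C@H](C)[C@@H](OC(=O)/C=C/C(C)=C/[C@H](C)CC)C=C(C)C | intermediate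
33 | (4S,5S,6S,9S)-9-(tert-butyldimethylsilyloxy)-6-ethynyl-2,5,6-trimethyl-8-oxoundeca-2,10-dien-4-yl (2E,4E,6R)-4,6-dimethylocta-2,4-dienoate | C#C[C@@](C)(CC(=O)[C@@H](O[Si](C)(C)C(C)(C)C)C=C)[C@H](C)[C@@H](OC(=O)/C=C/C(C)=C/[C@H](C)CC)C=C(C)C | intermediate
34 | (3S,4S,5S,8S)-8-(tert-butyldimethylsilyloxy)-7-oxo-11,12,13-trinoreremophila-1,9-dien-3-yl (2E,4E,6R)-4,6-dimethylocta-2,4-dienoate | O=C1C[C@]2(C)C(=C[C@@H]1O[Si](C)(C)C(C)(C)C)C=C[C@H](OC(=O)/C=C/C(C)=C/[C@H](C)CC)[C@H]2C | intermediate
35 | 2-bromoprop-2-en-1-ol | C=C(Br)CO | starting material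
36 | (2-bromoprop-2-enyloxy)(tert-butyl)dimethylsilane | C=C(Br)CO[Si](C)(C)C(C)(C)C | intermediate
37 | [3-(tert-butyldimethylsilyloxy)prop-1-en-2-yl]lithium | [Li]C(=C)CO[Si](C)(C)C(C)(C)C | intermediate
38 | dichloro[3-(tert-butyldimethylsilyloxy)prop-1-en-2-yl]cerium | C=C(CO[Si](C)(C)C(C)(C)C)[Ce](Cl)Cl | intermediate
39 | (3S,4S,5S,7S,8S)-8,13-bis(tert-butyldimethylsilyloxy)-7-hydroxyeremophila-1,9,11(12)-trien-3-yl (2E,4E,6R)-4,6-dimethylocta-2,4-dienoate | C=C(CO[Si](C)(C)C(C)(C)C)[C@@]1(O)C[C@]2(C)C(=C[C@@H]1O[Si](C)(C)C(C)(C)C)C=C[C@H](OC(=O)/C=C/C(C)=C/[C@H](C)CC)[C@H]2C | intermediate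
40 | (3S,4S,5S,7S,8S)-7,8,13-trihydroxyeremophila-1,9,11(12)-trien-3-yl (2E,4E,6R)-4,6-dimethylocta-2,4-dienoate | C=C(CO)[C@@]1(O)C[C@]2(C)C(=C[C@@H]1O)C=C[C@H](OC(=O)/C=C/C(C)=C/[C@H](C)CC)[C@H]2C | intermediate
41 | (3S,4S,5S,7S,8S)-13-acetoxy-7,8-dihydroxyeremophila-1,9,11(12)-trien-3-yl (2E,4E,6R)-4,6-dimethylocta-2,4-dienoate | C=C(COC(C)=O)[C@@]1(O)C[C@]2(C)C(=C[C@@H]1O)C=C[C@H](OC(=O)/C=C/C(C)=C/[C@H](C)CC)[C@H]2C | intermediate
42 | (3S,4S,5S,7S)-13-acetoxy-7-hydroxy-8-oxoeremophila-1,9,11(12)-trien-3-yl (2E,4E,6R)-4,6-dimethylocta-2,4-dienoate (CNP0160850.1) | C=C(COC(C)=O)[C@@]1(O)C[C@]2(C)C(=CC1=O)C=C[C@H](OC(=O)/C=C/C(C)=C/[C@H](C)CC)[C@H]2C | target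

Total step count: 26 (main chain 20; side-chain acid 4; reagent preparations 2).
Longest linear sequence: 20 steps (steps 1–11, 16, 17, 19, 20, 21, 23, 24, 25, 26).

Steps most likely to fail

Step 21. The cascade may stall after the catalyst has loaded on the C9 vinyl group, through chelation of ruthenium by the C7 carbonyl, or the β,γ-olefin of the α-silyloxy ketone may migrate under ruthenium hydride catalysis before ring A closes. The fallback sets out from alcohol 32: the same ene–yne–ene closure is run one oxidation level lower, where neither the chelating ketone nor the acidic C8 hydrogen is present, and should give the bicyclic C7 alcohol F1. Dess–Martin oxidation of F1 then comes back to the route at ketone 34.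

Step 23. Deprotonation at C8 (a hydrogen both α to the ketone and allylic to the diene) may compete with addition, and facial control may erode if ring A leaves the half-chair that holds the C5 methyl axial. The fallback sets out from ketone 34: the C8 silyl group is removed with pyridine-buffered HF to give the α-hydroxy ketone F2. F2 is treated with three equivalents of alkenylcerium 38, so that the first equivalent forms the C8 alkoxide; this alkoxide blocks enolisation toward C8 and chelates the carbonyl for attack from the face opposite the C5 methyl, giving the C13 silyl ether diol F3. Cleavage of the remaining silyl ether of F3 with HF·pyridine comes back to the route at triol 40.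

Step 11. Felkin–Anh control may be only moderate for an alkenyl Grignard reagent, and deprotonation of the alkyne or epimerisation of the α-methyl aldehyde would erode yield and diastereomeric purity. The fallback sets out from Weinreb amide 17: Grignard reagent 19 is added to the amide itself to give the enone F4. F4 is then reduced under reagent control (CBS reduction with the (S)-methyl oxazaborolidine and catecholborane at −78 °C, the isobutenyl group acting as the larger substituent), which comes back to the route at allylic alcohol 20.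

Further compounds
F1 | step 21 | (3S,4S,5S,7R,8S)-8-(tert-butyldimethylsilyloxy)-7-hydroxy-11,12,13-trinoreremophila-1,9-dien-3-yl (2E,4E,6R)-4,6-dimethylocta-2,4-dienoate | O[C@@H]1C[C@]2(C)C(=C[C@@H]1O[Si](C)(C)C(C)(C)C)C=C[C@H](OC(=O)/C=C/C(C)=C/[C@H](C)CC)[C@H]2C
F2 | step 23 | (3S,4S,5S,8S)-8-hydroxy-7-oxo-11,12,13-trinoreremophila-1,9-dien-3-yl (2E,4E,6R)-4,6-dimethylocta-2,4-dienoate | O=C1C[C@]2(C)C(=C[C@@H]1O)C=C[C@H](OC(=O)/C=C/C(C)=C/[C@H](C)CC)[C@H]2C
F3 | step 23 | (3S,4S,5S,7S,8S)-13-(tert-butyldimethylsilyloxy)-7,8-dihydroxyeremophila-1,9,11(12)-trien-3-yl (2E,4E,6R)-4,6-dimethylocta-2,4-dienoate | C=C(CO[Si](C)(C)C(C)(C)C)[C@@]1(O)C[C@]2(C)C(=C[C@@H]1O)C=C[C@H](OC(=O)/C=C/C(C)=C/[C@H](C)CC)[C@H]2C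
F4 | step 11 | (5S,6S)-6-(2,2-diethoxyethyl)-2,5,6-trimethyloct-2-en-7-yn-4-one | C#C[C@@](C)(CC(OCC)OCC)[C@H](C)C(=O)C=C(C)C
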